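Its constants are those of an exercise; no experiment stands behind them.

Z is the product wanted.

    E + G ⇌ E.G (K1 = 14 /M, k1 = 0.57 /M/s, Ea1 = 44.0 kJ/mol, ΔH1 = −59.0 kJ/mol)
    E → L (k2 = 0.032 /s, Ea2 = 101 kJ/mol)
    G + L ⇌ G.L (K3 = 19 /M, k3 = 0.083 /M/s, Ea3 = 74.0 kJ/mol, ΔH3 = −25.0 kJ/mol)
    E.G ⇌ Z (K4 = 5.0, k4 = 0.19 /s, Ea4 = 79.0 kJ/mol, ΔH4 = −8.00 kJ/mol)
    L → J (k5 = 0.093 /s, Ea5 = 74.0 kJ/mol)
    Z ⇌ X (K6 = 1.1, k6 = 0.015 /s, Ea6 = 79.0 kJ/mol, ΔH6 = 27.0 kJ/mol)
    (constants at 60 °C)

| flask | E | G | temperature | time | remark |
|---|---|---|---|---|---|
| grey | 0.050 M | 2.00 equiv | 60 °C | 1.5 min |  |
| blue | 0.050 M | 2.00 equiv | 20 °C | 1.5 min |  |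
| green | 0.050 M | 2.00 equiv |  | 1.5 min | at 60 °C until 25 s, from then on at 20 °C |
| amber | 0.050 M | 2.00 equiv | 40 °C | 1.5 min |  |

* the flask that comes out highest in amount of Z, in percent of the E charged, or "all alike" when all lie within 1.5 percentage points (grey / blue / green / amber / all alike)
* Z at the end, in percent of the E charged, grey
* Z at the end, in percent of the E charged, blue
* Z at the end, in percent of the E charged, green
* Z at the end, in percent of the E charged, amber

- constants are those at 60 °C; use the activation energies and enthalpies for any other temperature

An engineer can read the way to Z as two first-order stages in series. E feeds into E.G, and at the charged amount of G this is a pseudo-first-order stage with feed time τf, the reciprocal of its rate constant times the charged G. E.G then turns into Z with conversion time τz, the reciprocal of its rate constant. In blue, at 20 °C, τf is 153 s and τz is 258 s, and the run of 90 s is shorter than either. The output of two such stages starts with the square of time, so blue's start rate, carried through the run t, gives 0.5·(t/τf)·(t/τz) = 10.2 % of the E charged. This is the series allowance A: the share of the charge that has passed both stages, usable while it lies well below one.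

This reckoning takes two things that slow that rate in blue. E drains as it feeds, and the exact series response gives 7.56 %, a factor of 0.741. G falls as E binds it, which takes the feed down by a further factor of about 0.889 on average over the run. Together they leave 6.72 % for blue, and that is the figure this reckoning commits to. In amber the times are 48.4 s and 32.5 s, so A comes to 257 %. That is past the whole charge, and the formula no longer counts. This reckoning therefore says only that amber lies well above blue, and it stops there, with no figure for amber, grey or green.

The forecast gives 23 % for grey, 7 % for blue, 32 % for green and 41 % for amber, and names amber as highest, holding that “the intermediate 40 °C flask should give the most Z”. Its blue lies close to the reckoning above, and its other three figures go where the reckoning does not.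

The simulation gives 23.0 % for grey, 6.80 % for blue, 31.3 % for green and 42.4 % for amber, so amber is highest. Blue stays low because of the length of its run: its A is 10.2 %, and blue holds 6.80 % at 1.5 min against 67.7 % at 15.0 min, a gain of 61 percentage points. That length is also what would overturn the forecast's choice of highest flask, since there blue stands above amber's 43.2 %.

A flask like amber kept at 15 °C has A = 4.27 %, which is 0.419 of blue's. Computed, it holds 3.23 % of Z.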